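**Retrosynthetic overview**

1. The bicycle is numbered as a 2,4,5,6,7,7a-hexahydro-1H-inden-2-one: ring A is the cyclohexane (C3a, C4, C5, C6, C7, C7a), ring B the cyclopentenone (C1, C2, C3, C3a, C7a). End game: the C7 tert-butyl ester gives the acid, the 2-formylallyl group at C1 comes from α-methylenation of a 3-oxopropyl chain, and the C4 trienoate (acid 13, from (R)-2-methylbutan-1-ol by Wittig and Horner–Wadsworth–Emmons olefination) is attached before ring B exists.
2. Key disconnection: the C1–C7a bond of ring B, by a gold-catalysed Rautenstrauch rearrangement of propargylic pivalate 18. The enabling feature is that in ring B the C2 ketone lies between sp3 C1 and the C3=C3a double bond, while C3a and C7a also belong to ring A. Ring B is therefore the cyclopent-2-enone that a 3-acyloxy-1,4-enyne delivers when its alkene is the tetrasubstituted C3a=C7a bond of a cyclohexene and C3 is the exocyclic carbinol.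
3. This one operation should give ring B, the C2 carbonyl (1,2-oxygen transposition), the quaternary C7a (chirality transfer from a catalyst-set carbinol, matched with the cis C4/C7 substituents) and C1 (thermodynamic), with fourteen of the fifteen skeletal carbons and the ester in place.
4. Precursor 18: ring A from tert-butyl acetoacetate and methyl vinyl ketone (tert-butyl Hagemann's ester), then α-iodination, CBS reduction (C4), esterification, carbonylative Sonogashira coupling with alkyne 15, Noyori transfer hydrogenation and pivaloylation.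
5. Ring order: ring A first (step 1), ring B last (step 12).

Key step: step 12

Remark: (R)-2-methylbutan-1-ol 7, the less common enantiomer of the chiral-pool alcohol, is taken as purchasable.

Abbreviations: "trienoyl" = (2E,4E,6E,8R)-6,8-dimethyldeca-2,4,6-trienoyl; TBS = tert-butyldimethylsilyl.

**Route**

Step 1
Reactants: 1 tert-butyl 3-oxobutanoate; 2 but-3-en-2-one
Product: 4 rac-tert-butyl 2-methyl-4-oxocyclohex-2-ene-1-carboxylate, via tert-butyl 2-acetyl-5-oxohexanoate 3 (not isolated)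
Conditions: KOt-Bu (cat.), t-BuOH, 0 °C to rt; then pyrrolidine (cat.), AcOH (cat.), toluene, reflux, Dean–Stark
Reagents that add atoms: none
Why: Michael addition of the β-keto ester to the enone followed by enamine-mediated intramolecular aldol condensation of the methyl ketone onto the acetoacetate carbonyl (Robinson annulation, the Hagemann's ester synthesis) should close ring A; the ester-bearing stereocenter is formed racemic.

Step 2
Reactants: 4 rac-tert-butyl Hagemann's ester
Product: 5 rac-tert-butyl 3-iodo-2-methyl-4-oxocyclohex-2-ene-1-carboxylate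
Conditions: I2, pyridine, 4-(dimethylamino)pyridine (cat.), CH2Cl2, 0 °C to rt, dark
Reagents that add atoms: iodine, II
Why: Johnson-type α-iodination of a cyclic enone at C3, the enone α-carbon at which Hagemann-type esters are normally substituted through their dienol; no stereocenter is set.

Step 3
Reactants: 5 rac-iodoenone
Product: 6 tert-butyl (1R,4S)-4-hydroxy-3-iodo-2-methylcyclohex-2-ene-1-carboxylate (cis)
Conditions: (R)-1-methyl-3,3-diphenyltetrahydro-1H,3H-pyrrolo[1,2-c][1,3,2]oxazaborole (0.2 equiv), BH3·SMe2, THF, −30 °C; MeOH; chromatography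
Reagents that add atoms: none
Why: Corey–Bakshi–Shibata reduction with the α-iodoalkenyl group as the large substituent should give the (4S)-carbinol under catalyst control from both enantiomers of 5, so the (1R)-enantiomer gives cis-6 and the (1S)-enantiomer gives the trans diastereomer, which is removed by chromatography (at most half of 5 is used); this fixes the later C4 and C7.

Step 4
Reactants: 7 (R)-2-methylbutan-1-ol
Product: 8 (R)-2-methylbutanal
Conditions: 2,2,6,6-tetramethylpiperidin-1-oxyl (cat.), KBr (cat.), NaOCl, NaHCO3, CH2Cl2/H2O, 0 °C; dried solution used directly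
Reagents that add atoms: none
Why: nitroxyl-catalysed hypochlorite oxidation of a primary alcohol stops at the aldehyde and, being buffered and cold, should leave the α-stereocenter intact.

Step 5
Reactants: 8 (R)-2-methylbutanal; 9 2-(triphenyl-λ5-phosphanylidene)propanal
Product: 10 (2E,4R)-2,4-dimethylhex-2-enal
Conditions: toluene, 80 °C
Reagents that add atoms: none
Why: Wittig olefination with a stabilised formyl ylide should give the (E)-trisubstituted enal; the allylic stereocenter comes from 8.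

Step 6
Reactants: 10 (2E,4R)-2,4-dimethylhex-2-enal; 11 ethyl (2E)-4-(diethoxyphosphoryl)but-2-enoate
Product: 12 ethyl (2E,4E,6E,8R)-6,8-dimethyldeca-2,4,6-trienoate
Conditions: LiN(SiMe3)2, THF, −78 °C to 0 °C
Reagents that add atoms: none
Why: vinylogous Horner–Wadsworth–Emmons olefination should form the new C4=C5 bond with E geometry and keeps the E C2=C3 bond of the phosphonate.

Step 7
Reactants: 12 ethyl trienoate
Product: 13 (2E,4E,6E,8R)-6,8-dimethyldeca-2,4,6-trienoic acid
Conditions: LiOH, THF/MeOH/H2O, rt; then aq. HCl to pH 3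
Reagents that add atoms: lithium hydroxide, [Li+].[OH-]
Why: saponification of the ethyl ester (acyl–oxygen cleavage) should not touch the triene or the remote stereocenter.

Step 8
Reactants: 6 cis-iodo alcohol; 13 trienoic acid
Product: 14 tert-butyl (1R,4S)-3-iodo-2-methyl-4-(trienoyloxy)cyclohex-2-ene-1-carboxylate
Conditions: N-(3-dimethylaminopropyl)-N′-ethylcarbodiimide hydrochloride, 4-(dimethylamino)pyridine (cat.), CH2Cl2, 0 °C to rt
Reagents that add atoms: none
Why: Steglich-type carbodiimide esterification of the unhindered allylic alcohol takes place at the acyl carbon, so C4 keeps its configuration, and the final ester serves as the only protection of this oxygen.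

Step 9
Reactants: 14 iodo trienoate ester; 15 tert-butyldimethyl(pent-4-yn-1-yloxy)silane
Product: 16 tert-butyl (1R,4S)-3-{6-[(TBS)oxy]hex-2-ynoyl}-2-methyl-4-(trienoyloxy)cyclohex-2-ene-1-carboxylate
Conditions: CO (1 atm), PdCl2(PPh3)2 (5 mol%), CuI (5 mol%), Et3N, THF, rt
Reagents that add atoms: carbon monoxide, [C-]#[O+]
Why: carbonylative Sonogashira coupling (oxidative addition of the vinyl iodide, CO insertion, alkynyl transfer from copper) should give the alkynyl ketone; the allylic ester should not ionise because the vinyl iodide reacts first and the alkene is tetrasubstituted.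

Step 10
Reactants: 16 ynone
Product: 17 tert-butyl (1R,4S)-3-{(1R)-6-[(TBS)oxy]-1-hydroxyhex-2-yn-1-yl}-2-methyl-4-(trienoyloxy)cyclohex-2-ene-1-carboxylate
Conditions: Ru[(S,S)-TsDPEN](p-cymene) (2 mol%), i-PrOH, rt
Reagents that add atoms: none
Why: Noyori asymmetric transfer hydrogenation of an alkynyl ketone, with the alkyne as the directing π-substituent, should deliver hydride under catalyst control to give the (R)-carbinol and leave the trienoate and the tetrasubstituted alkene untouched.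

Step 11
Reactants: 17 propargylic alcohol
Product: 18 tert-butyl (1R,4S)-3-{(1R)-6-[(TBS)oxy]-1-[(2,2-dimethylpropanoyl)oxy]hex-2-yn-1-yl}-2-methyl-4-(trienoyloxy)cyclohex-2-ene-1-carboxylate
Conditions: pivaloyl chloride, pyridine, 4-(dimethylamino)pyridine (cat.), CH2Cl2, 0 °C
Reagents that add atoms: pivaloyl chloride, CC(C)(C)C(Cl)=O
Why: O-acylation with retention at the carbinol carbon; the weak base and low temperature should prevent migration of the neighbouring trienoyl group.

Step 12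
Reactants: 18 propargylic pivalate
Product: 20 tert-butyl (1R,4S,7R,7aS)-1-{3-[(TBS)oxy]propyl}-7a-methyl-2-oxo-4-(trienoyloxy)-2,4,5,6,7,7a-hexahydro-1H-indene-7-carboxylate, via dienyl pivalate 19 (not isolated)
Conditions: AuCl(PPh3) (5 mol%), AgSbF6 (5 mol%), MeCN containing H2O (2 equiv), −20 °C to rt; then 1,8-diazabicyclo[5.4.0]undec-7-ene (0.1 equiv), CH2Cl2, 0 °C
Reagents that add atoms: none
Why: Cationic monovalent gold activates the alkyne, the pivalate carbonyl adds to the proximal alkyne carbon (1,2-acyloxy shift), and the resulting gold-bound 2-pivaloyloxypentadienyl cation closes between the former distal alkyne carbon and the tetrasubstituted ring alkene carbon to give dienyl pivalate 19, which the wet acetonitrile hydrolyses to the enone. The closest known reaction type is the gold-catalysed Rautenstrauch rearrangement of 3-acyloxy-1,4-enynes to cyclopent-2-enones, which tolerates substituted alkynes and alkenes and transfers the carbinol chirality. Ring B closes by a conrotatory 4π electrocyclisation that forms the C1–C7a bond (formally 5-endo, but pericyclic and so not subject to the endo-trig restriction). Quaternary C7a is controlled by the (R)-carbinol: the C–C bond forms on the alkene face anti to the departing C–O bond, which is also the face opposite to the cis C4 acyloxy and C7 ester groups, so catalyst-derived and substrate control are matched. C1 arises by protonation during enol ester hydrolysis and is equilibrated by the amidine base to the isomer with the side chain trans to the C7-bearing branch, that is cis to the angular methyl. The step needs 1,2- rather than 1,3-acyloxy migration and ring closure rather than allene formation, which the adjacent electron-rich tetrasubstituted alkene and the low temperature should favour.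

Step 13
Reactants: 20 bicyclic enone silyl ether
Product: 21 tert-butyl (1R,4S,7R,7aS)-1-(3-hydroxypropyl)-7a-methyl-2-oxo-4-(trienoyloxy)-2,4,5,6,7,7a-hexahydro-1H-indene-7-carboxylate
Conditions: HF·pyridine, pyridine, THF, 0 °C to rt
Reagents that add atoms: none
Why: fluoride cleavage of the primary silyl ether under buffered conditions should leave the esters, the enone and C1 unaffected.

Step 14
Reactants: 21 primary alcohol
Product: 22 tert-butyl (1R,4S,7R,7aS)-7a-methyl-2-oxo-1-(3-oxopropyl)-4-(trienoyloxy)-2,4,5,6,7,7a-hexahydro-1H-indene-7-carboxylate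
Conditions: Dess–Martin periodinane, NaHCO3, CH2Cl2, 0 °C to rt
Reagents that add atoms: none
Why: Dess–Martin oxidation of the primary alcohol to the aldehyde under buffered, non-epimerising conditions.

Step 15
Reactants: 22 aldehyde
Product: 23 tert-butyl (1R,4S,7R,7aS)-1-(2-formylprop-2-en-1-yl)-7a-methyl-2-oxo-4-(trienoyloxy)-2,4,5,6,7,7a-hexahydro-1H-indene-7-carboxylate
Conditions: aq. HCHO (37%), pyrrolidine (10 mol%), propionic acid (10 mol%), i-PrOH, 45 °C
Reagents that add atoms: formaldehyde, C=O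
Why: organocatalytic α-methylenation of an aldehyde (Mannich condensation through the pyrrolidine enamine, then β-elimination of the amine) should be selective for the aldehyde over the hindered ring ketone; C1 is already in its thermodynamic configuration.

Step 16
Reactants: 23 enal tert-butyl ester
Product: 24 (1R,4S,7R,7aS)-1-(2-formylprop-2-en-1-yl)-7a-methyl-2-oxo-4-(trienoyloxy)-2,4,5,6,7,7a-hexahydro-1H-indene-7-carboxylic acid (target)
Conditions: CF3CO2H/CH2Cl2 (1:4), 0 °C
Reagents that add atoms: none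
Why: acidolysis of the tert-butyl ester by alkyl–oxygen cleavage (loss of isobutene) should free the acid without touching any stereocenter or the C4 ester, whose ionisation would place a cation next to the enone.

**Compound list**

1 | tert-butyl 3-oxobutanoate | CC(=O)CC(=O)OC(C)(C)C | starting material
2 | but-3-en-2-one | CC(=O)C=C | starting material
3 | tert-butyl 2-acetyl-5-oxohexanoate (racemic, not isolated) | CC(=O)CCC(C(C)=O)C(=O)OC(C)(C)C | intermediate
4 | rac-tert-butyl 2-methyl-4-oxocyclohex-2-ene-1-carboxylate | CC1=CC(=O)CCC1C(=O)OC(C)(C)C | intermediate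
5 | rac-tert-butyl 3-iodo-2-methyl-4-oxocyclohex-2-ene-1-carboxylate | CC1=C(I)C(=O)CCC1C(=O)OC(C)(C)C | intermediate
6 | tert-butyl (1R,4S)-4-hydroxy-3-iodo-2-methylcyclohex-2-ene-1-carboxylate | IC1=C(C)[C@H](C(=O)OC(C)(C)C)CC[C@@H]1O | intermediate
7 | (R)-2-methylbutan-1-ol | OC[C@H](C)CC | starting material
8 | (R)-2-methylbutanal | O=C[C@H](C)CC | intermediate
9 | 2-(triphenyl-λ5-phosphanylidene)propanal | CC(C=O)=P(c1ccccc1)(c1ccccc1)c1ccccc1 | starting material
10 | (2E,4R)-2,4-dimethylhex-2-enal | O=C/C(C)=C/[C@H](C)CC | intermediate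
11 | ethyl (2E)-4-(diethoxyphosphoryl)but-2-enoate | CCOC(=O)/C=C/CP(=O)(OCC)OCC | starting material
12 | ethyl (2E,4E,6E,8R)-6,8-dimethyldeca-2,4,6-trienoate | CCOC(=O)/C=C/C=C/C(C)=C/[C@H](C)CC | intermediate
13 | (2E,4E,6E,8R)-6,8-dimethyldeca-2,4,6-trienoic acid | OC(=O)/C=C/C=C/C(C)=C/[C@H](C)CC | intermediate
14 | tert-butyl (1R,4S)-4-{[(2E,4E,6E,8R)-6,8-dimethyldeca-2,4,6-trienoyl]oxy}-3-iodo-2-methylcyclohex-2-ene-1-carboxylate | IC1=C(C)[C@H](C(=O)OC(C)(C)C)CC[C@@H]1OC(=O)/C=C/C=C/C(C)=C/[C@H](C)CC | intermediate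
15 | tert-butyldimethyl(pent-4-yn-1-yloxy)silane | C#CCCCO[Si](C)(C)C(C)(C)C | starting material
16 | tert-butyl (1R,4S)-3-{6-[(tert-butyldimethylsilyl)oxy]hex-2-ynoyl}-4-{[(2E,4E,6E,8R)-6,8-dimethyldeca-2,4,6-trienoyl]oxy}-2-methylcyclohex-2-ene-1-carboxylate | O=C(C#CCCCO[Si](C)(C)C(C)(C)C)C1=C(C)[C@H](C(=O)OC(C)(C)C)CC[C@@H]1OC(=O)/C=C/C=C/C(C)=C/[C@H](C)CC | intermediate
17 | tert-butyl (1R,4S)-3-{(1R)-6-[(tert-butyldimethylsilyl)oxy]-1-hydroxyhex-2-yn-1-yl}-4-{[(2E,4E,6E,8R)-6,8-dimethyldeca-2,4,6-trienoyl]oxy}-2-methylcyclohex-2-ene-1-carboxylate | O[C@H](C#CCCCO[Si](C)(C)C(C)(C)C)C1=C(C)[C@H](C(=O)OC(C)(C)C)CC[C@@H]1OC(=O)/C=C/C=C/C(C)=C/[C@H](C)CC | intermediate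
18 | tert-butyl (1R,4S)-3-{(1R)-6-[(tert-butyldimethylsilyl)oxy]-1-[(2,2-dimethylpropanoyl)oxy]hex-2-yn-1-yl}-4-{[(2E,4E,6E,8R)-6,8-dimethyldeca-2,4,6-trienoyl]oxy}-2-methylcyclohex-2-ene-1-carboxylate | CC(C)(C)C(=O)O[C@H](C#CCCCO[Si](C)(C)C(C)(C)C)C1=C(C)[C@H](C(=O)OC(C)(C)C)CC[C@@H]1OC(=O)/C=C/C=C/C(C)=C/[C@H](C)CC | intermediate
19 | tert-butyl (4S,7R,7aS)-1-{3-[(tert-butyldimethylsilyl)oxy]propyl}-4-{[(2E,4E,6E,8R)-6,8-dimethyldeca-2,4,6-trienoyl]oxy}-2-[(2,2-dimethylpropanoyl)oxy]-7a-methyl-5,6,7,7a-tetrahydro-4H-indene-7-carboxylate (not isolated) | CC(C)(C)[Si](C)(C)OCCCC1=C(OC(=O)C(C)(C)C)C=C2[C@@H](OC(=O)/C=C/C=C/C(C)=C/[C@H](C)CC)CC[C@@H](C(=O)OC(C)(C)C)[C@@]21C | intermediate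
20 | tert-butyl (1R,4S,7R,7aS)-1-{3-[(tert-butyldimethylsilyl)oxy]propyl}-4-{[(2E,4E,6E,8R)-6,8-dimethyldeca-2,4,6-trienoyl]oxy}-7a-methyl-2-oxo-2,4,5,6,7,7a-hexahydro-1H-indene-7-carboxylate | CC(C)(C)[Si](C)(C)OCCC[C@H]1C(=O)C=C2[C@@H](OC(=O)/C=C/C=C/C(C)=C/[C@H](C)CC)CC[C@@H](C(=O)OC(C)(C)C)[C@@]21C | intermediate
21 | tert-butyl (1R,4S,7R,7aS)-4-{[(2E,4E,6E,8R)-6,8-dimethyldeca-2,4,6-trienoyl]oxy}-1-(3-hydroxypropyl)-7a-methyl-2-oxo-2,4,5,6,7,7a-hexahydro-1H-indene-7-carboxylate | OCCC[C@H]1C(=O)C=C2[C@@H](OC(=O)/C=C/C=C/C(C)=C/[C@H](C)CC)CC[C@@H](C(=O)OC(C)(C)C)[C@@]21C | intermediate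
22 | tert-butyl (1R,4S,7R,7aS)-4-{[(2E,4E,6E,8R)-6,8-dimethyldeca-2,4,6-trienoyl]oxy}-7a-methyl-2-oxo-1-(3-oxopropyl)-2,4,5,6,7,7a-hexahydro-1H-indene-7-carboxylate | O=CCC[C@H]1C(=O)C=C2[C@@H](OC(=O)/C=C/C=C/C(C)=C/[C@H](C)CC)CC[C@@H](C(=O)OC(C)(C)C)[C@@]21C | intermediate
23 | tert-butyl (1R,4S,7R,7aS)-4-{[(2E,4E,6E,8R)-6,8-dimethyldeca-2,4,6-trienoyl]oxy}-1-(2-formylprop-2-en-1-yl)-7a-methyl-2-oxo-2,4,5,6,7,7a-hexahydro-1H-indene-7-carboxylate | C=C(C=O)C[C@H]1C(=O)C=C2[C@@H](OC(=O)/C=C/C=C/C(C)=C/[C@H](C)CC)CC[C@@H](C(=O)OC(C)(C)C)[C@@]21C | intermediate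
24 | (1R,4S,7R,7aS)-4-{[(2E,4E,6E,8R)-6,8-dimethyldeca-2,4,6-trienoyl]oxy}-1-(2-formylprop-2-en-1-yl)-7a-methyl-2-oxo-2,4,5,6,7,7a-hexahydro-1H-indene-7-carboxylic acid | C=C(C=O)C[C@H]1C(=O)C=C2[C@@H](OC(=O)/C=C/C=C/C(C)=C/[C@H](C)CC)CC[C@@H](C(=O)O)[C@@]21C | target

**Step count and risks**

Total step count: 16. Longest linear sequence: 13 steps (steps 4 to 7, then 8 to 16, from (R)-2-methylbutan-1-ol); the ring A branch (steps 1 to 3, then 8 to 16) is 12 steps.

Three steps most likely to fail: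

1. Step 12 (key step). What may go wrong: with the internal, alkyl-substituted alkyne the pivalate may migrate 1,3 instead of 1,2, which leads to an allenyl pivalate and loss of the ring closure, or turnover at the hindered tetrasubstituted alkene may be slow. Fallback (sets out from 14, comes back at 23): the side chain is taken off the alkyne so that the rearrangement runs on a terminal alkyne, the substrate class for which the 1,2-shift is most secure, and C1 is alkylated afterwards. Carbonylative Sonogashira coupling of 14 with ethynyltrimethylsilane (CO, PdCl2(PPh3)2, CuI, Et3N) gives the silyl ynone tert-butyl (1R,4S)-2-methyl-4-(trienoyloxy)-3-[3-(trimethylsilyl)prop-2-ynoyl]cyclohex-2-ene-1-carboxylate F1. Transfer hydrogenation as in step 10 gives tert-butyl (1R,4S)-3-[(1S)-1-hydroxy-3-(trimethylsilyl)prop-2-yn-1-yl]-2-methyl-4-(trienoyloxy)cyclohex-2-ene-1-carboxylate F2, which has the same spatial arrangement as 17. Bu4NF/AcOH removes the silyl group to give tert-butyl (1R,4S)-3-[(1R)-1-hydroxyprop-2-yn-1-yl]-2-methyl-4-(trienoyloxy)cyclohex-2-ene-1-carboxylate F3, and pivaloyl chloride/pyridine gives tert-butyl (1R,4S)-3-{(1R)-1-[(2,2-dimethylpropanoyl)oxy]prop-2-yn-1-yl}-2-methyl-4-(trienoyloxy)cyclohex-2-ene-1-carboxylate F4. AuCl(PPh3)/AgSbF6 in wet MeCN then gives, through tert-butyl (4S,7R,7aS)-2-[(2,2-dimethylpropanoyl)oxy]-7a-methyl-4-(trienoyloxy)-5,6,7,7a-tetrahydro-4H-indene-7-carboxylate F5 (not isolated), the enone tert-butyl (4S,7R,7aS)-7a-methyl-2-oxo-4-(trienoyloxy)-2,4,5,6,7,7a-hexahydro-1H-indene-7-carboxylate F6, which carries a CH2 group at C1. Kinetic enolisation at C1 (LiN(SiMe3)2, THF, −78 °C) and alkylation with excess 3-chloro-2-(chloromethyl)prop-1-ene, followed by amidine equilibration of C1, gives tert-butyl (1R,4S,7R,7aS)-1-[2-(chloromethyl)prop-2-en-1-yl]-7a-methyl-2-oxo-4-(trienoyloxy)-2,4,5,6,7,7a-hexahydro-1H-indene-7-carboxylate F7. Kornblum oxidation (NaI, NaHCO3, DMSO) converts the allylic chloride into enal 23.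

2. Step 9. What may go wrong: alkynyl transfer to the vinyl palladium intermediate before CO insertion (plain Sonogashira coupling), or slow oxidative addition at the hindered tetrasubstituted vinyl iodide. Fallback (sets out from 14, comes back at 16): alkyne 15 is formylated (n-BuLi, THF, −78 °C; then DMF) to 6-[(tert-butyldimethylsilyl)oxy]hex-2-ynal F8. Nozaki–Hiyama–Kishi coupling of 14 with F8 (CrCl2, NiCl2 cat., DMSO/THF) gives the carbinol as a mixture of 17 and its carbinol epimer tert-butyl (1R,4S)-3-{(1S)-6-[(tert-butyldimethylsilyl)oxy]-1-hydroxyhex-2-yn-1-yl}-2-methyl-4-(trienoyloxy)cyclohex-2-ene-1-carboxylate F9. Dess–Martin oxidation of the mixture gives ynone 16.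

3. Step 10. What may go wrong: hydride delivery with low or reversed facial preference because the ketone carries two unsaturated groups, or competing conjugate reduction of the ynone. Fallback (sets out from 14, comes back at 17): reductive carbonylation of 14 (CO, Pd(PPh3)4, Bu3SnH, THF, 50 °C) gives the enal tert-butyl (1R,4S)-3-formyl-2-methyl-4-(trienoyloxy)cyclohex-2-ene-1-carboxylate F10. Ligand-controlled addition of the zinc acetylide of 15 (Me2Zn, the ProPhenol ligand enantiomer that gives the (R)-carbinol, toluene) then gives 17 directly.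

**Further compounds**

F1 | step 12 | tert-butyl (1R,4S)-4-{[(2E,4E,6E,8R)-6,8-dimethyldeca-2,4,6-trienoyl]oxy}-2-methyl-3-[3-(trimethylsilyl)prop-2-ynoyl]cyclohex-2-ene-1-carboxylate | C[Si](C)(C)C#CC(=O)C1=C(C)[C@H](C(=O)OC(C)(C)C)CC[C@@H]1OC(=O)/C=C/C=C/C(C)=C/[C@H](C)CC
F2 | step 12 | tert-butyl (1R,4S)-4-{[(2E,4E,6E,8R)-6,8-dimethyldeca-2,4,6-trienoyl]oxy}-3-[(1S)-1-hydroxy-3-(trimethylsilyl)prop-2-yn-1-yl]-2-methylcyclohex-2-ene-1-carboxylate | O[C@H](C#C[Si](C)(C)C)C1=C(C)[C@H](C(=O)OC(C)(C)C)CC[C@@H]1OC(=O)/C=C/C=C/C(C)=C/[C@H](C)CC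
F3 | step 12 | tert-butyl (1R,4S)-4-{[(2E,4E,6E,8R)-6,8-dimethyldeca-2,4,6-trienoyl]oxy}-3-[(1R)-1-hydroxyprop-2-yn-1-yl]-2-methylcyclohex-2-ene-1-carboxylate | O[C@H](C#C)C1=C(C)[C@H](C(=O)OC(C)(C)C)CC[C@@H]1OC(=O)/C=C/C=C/C(C)=C/[C@H](C)CC
F4 | step 12 | tert-butyl (1R,4S)-4-{[(2E,4E,6E,8R)-6,8-dimethyldeca-2,4,6-trienoyl]oxy}-3-{(1R)-1-[(2,2-dimethylpropanoyl)oxy]prop-2-yn-1-yl}-2-methylcyclohex-2-ene-1-carboxylate | CC(C)(C)C(=O)O[C@H](C#C)C1=C(C)[C@H](C(=O)OC(C)(C)C)CC[C@@H]1OC(=O)/C=C/C=C/C(C)=C/[C@H](C)CC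
F5 | step 12 | tert-butyl (4S,7R,7aS)-4-{[(2E,4E,6E,8R)-6,8-dimethyldeca-2,4,6-trienoyl]oxy}-2-[(2,2-dimethylpropanoyl)oxy]-7a-methyl-5,6,7,7a-tetrahydro-4H-indene-7-carboxylate | C1=C(OC(=O)C(C)(C)C)C=C2[C@@H](OC(=O)/C=C/C=C/C(C)=C/[C@H](C)CC)CC[C@@H](C(=O)OC(C)(C)C)[C@@]21C
F6 | step 12 | tert-butyl (4S,7R,7aS)-4-{[(2E,4E,6E,8R)-6,8-dimethyldeca-2,4,6-trienoyl]oxy}-7a-methyl-2-oxo-2,4,5,6,7,7a-hexahydro-1H-indene-7-carboxylate | C1C(=O)C=C2[C@@H](OC(=O)/C=C/C=C/C(C)=C/[C@H](C)CC)CC[C@@H](C(=O)OC(C)(C)C)[C@@]21C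
F7 | step 12 | tert-butyl (1R,4S,7R,7aS)-1-[2-(chloromethyl)prop-2-en-1-yl]-4-{[(2E,4E,6E,8R)-6,8-dimethyldeca-2,4,6-trienoyl]oxy}-7a-methyl-2-oxo-2,4,5,6,7,7a-hexahydro-1H-indene-7-carboxylate | C=C(CCl)C[C@H]1C(=O)C=C2[C@@H](OC(=O)/C=C/C=C/C(C)=C/[C@H](C)CC)CC[C@@H](C(=O)OC(C)(C)C)[C@@]21C
F8 | step 9 | 6-[(tert-butyldimethylsilyl)oxy]hex-2-ynal | O=CC#CCCCO[Si](C)(C)C(C)(C)C
F9 | step 9 | tert-butyl (1R,4S)-3-{(1S)-6-[(tert-butyldimethylsilyl)oxy]-1-hydroxyhex-2-yn-1-yl}-4-{[(2E,4E,6E,8R)-6,8-dimethyldeca-2,4,6-trienoyl]oxy}-2-methylcyclohex-2-ene-1-carboxylate | O[C@@H](C#CCCCO[Si](C)(C)C(C)(C)C)C1=C(C)[C@H](C(=O)OC(C)(C)C)CC[C@@H]1OC(=O)/C=C/C=C/C(C)=C/[C@H](C)CC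
F10 | step 10 | tert-butyl (1R,4S)-4-{[(2E,4E,6E,8R)-6,8-dimethyldeca-2,4,6-trienoyl]oxy}-3-formyl-2-methylcyclohex-2-ene-1-carboxylate | O=CC1=C(C)[C@H](C(=O)OC(C)(C)C)CC[C@@H]1OC(=O)/C=C/C=C/C(C)=C/[C@H](C)CC
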